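The runs stem from a simulated flask from invented constants; scatter was added.

What struck me first in these runs was how slow they were: after 10.0 d the larch run had turned 33 % of its solid substrate into target, and the alder run 16 %.

all flasks: free catalyst 9.4 mM
- larch: solid substrate 0.31 M; partner 0.94 M; run made earlier
- alder: solid substrate 0.70 M; partner 0.94 M; run made earlier
- flask: solid substrate 0.47 M; partner 0.940 M; time 10 d

| run | time / d | target / % | starting material / % |
|---|---|---|---|
| larch | 2.08 | 7 | 7 |
| larch | 4.00 | 19 | 10 |
| larch | 6.00 | 26 | 12 |
| larch | 8.00 | 30 | 14 |
| larch | 10.0 | 33 | 21 |
| larch | 12.0 | 35 | 25 |
| alder | 2.08 | 0 | 1 |
| alder | 4.00 | 8 | 3 |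
| alder | 6.00 | 12 | 3 |
| alder | 8.00 | 15 | 7 |
| alder | 10.0 | 16 | 8 |
| alder | 12.0 | 16 | 14 |

(each reading ± 1.5 percentage points)

- given per volume of solution although it is solid: solid substrate
- the numbers in the tables scatter by 1.5 percentage points (one standard deviation)
- reactions considered so far: starting material + free catalyst -> catalyst intermediate A; partner + catalyst intermediate A -> catalyst intermediate B; catalyst intermediate B <-> catalyst intermediate C; catalyst intermediate C <-> free catalyst + target; solid substrate <-> starting material; partner -> decomposed reagent
- at the start none of the solid substrate is in solution
- starting material means what is dissolved; the solid is not counted in it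

- south-west: doubling the dissolution coefficient of the solid substrate, all else as stated
- east: doubling the amount of free catalyst, all else as stated
- south: doubling the solubility of the solid substrate, all else as stated
- north: doubling the amount of partner, all else as stated

* the target standing at 10 d, as a percentage of the solid substrate charged
* concentration of starting material in solution at 5.0 d, in percent of saturation
* the change that raises the amount of target at 10 d, in percent of the solid substrate charged most ("none" if none brings more than 2 percentage points) (south-west / east / south / north / none)
* amount of target at 10 d, in percent of the solid substrate charged, after north

Percentages hid the pattern, so I turned them into concentrations. At 10.0 d the larch run held 0.102 M of target and the alder run 0.112 M, although alder had 2.26 times the charge. That gap was smaller than the scatter of one alder reading, 0.0105 M. The mean, 0.107 M, I called the ten-day level c*: the target in mol per litre at 10 d, with partner and free catalyst held as charged here and the solid substrate charge lying between those of the larch and alder runs. Dividing by the charge of this flask gave me 22.8 %.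

My doubt was that equal levels might mean equal supply from the dissolving solid. But in the larch run between 8.00 d and 12.0 d starting material gained 11 percentage points and target 5 points, so more dissolved material stayed unused than was turned into target.

My second doubt was that the level might be a passing value. So I looked at what was left instead of what was made. The share of the last larch target reading still to come was 45.7 % at 4.00 d and 14.3 % at 8.00 d. Read off these scattered readings, with the last one taken as the end, that is a fade with a half-life of 2.38 d, shorter than the 10 d asked. I suspected the partner, which decomposes.

The forecast gave 22 % of target at 10 d, 15 % of saturation at 5.0 d, east as best change and 31 % of target after north, holding: “Catalyst helps under either explanation, so east is best”.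

The flask gave 22.7 % at 10 d, which is 0.107 M against c* of 0.107 M; 30.0 % of saturation at 5.0 d; south as best change, worth 9.1 points; and 27.6 % after north. This flask, charged instead with 0.603 M of solid substrate, moved its target percentage at 10 d by 5 points, and c* reckons a fall of 5.0 points. starting material + free catalyst → catalyst intermediate A (k = 0.0683 L mol⁻¹ min⁻¹); partner + catalyst intermediate A → catalyst intermediate B (k = 0.0516 L mol⁻¹ min⁻¹); catalyst intermediate B ⇌ catalyst intermediate C (K = 19.6, k = 1.28 min⁻¹); catalyst intermediate C ⇌ free catalyst + target (K = 0.312 M, k = 0.00621 min⁻¹); solid substrate ⇌ starting material, rate k5*(cs5 - [starting material]) while solid is left; crystals form when [starting material] > cs5 (solubility = 0.110 M, k = 1.64 × 10⁻⁴ min⁻¹); partner → decomposed reagent (k = 2.72 × 10⁻⁴ min⁻¹)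

In this flask the partner's half-life by decomposition was 1.77 d, far shorter than the 25 d it had at 1.50 d by turning with catalyst intermediate A into catalyst intermediate B. At 10.0 d the flask held 0.831 M of decomposed reagent and 0.20 % of the partner charged.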